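## Structural features

The target 13 is a flavanone: aromatic ring A is fused through C4a and C8a to the dihydropyran-4-one ring C (O1, C2, C3, C4), and C2 carries the 3,4-dimethoxyphenyl ring B. Ring A is fully substituted except at C8: a hydroxyl at C5 that is hydrogen-bonded to the C4 carbonyl, the ten-carbon geranyl chain at C6 and a methoxy group at C7. C2 (S) is the only stereocentre and has no stereogenic neighbour; the only other stereo-element is the E-trisubstituted C2''=C3'' alkene of the chain, whose terminal C6''=C7'' alkene is symmetrical. The fragile point is the C2–O1 bond, a benzylic ether β to the ketone: base, strong acid or ultraviolet light open ring C to the 2'-hydroxychalcone, and reclosure racemises C2; in addition the 5-OH can add to the neighbouring chain under acid to give a chroman, and both oxygenated rings are easily over-halogenated or oxidised. The real difficulty is therefore not the skeleton, which (2S)-hesperetin 1 supplies with C2 already set, but placing the chain at C6 instead of C8, with E geometry, under conditions that leave C2 alone. The key step uses the fact that the methyl-bearing C2''=C3'' alkene lies γ,δ to C6'': with C6'' as an aldehyde carbon, the segment C2''–C6'' is the retron of an aliphatic Claisen rearrangement, which forms C4''–C5'' from the C2''-O-vinyl ether of a 2-methylallylic alcohol and turns a carbinol centre of either configuration into the E alkene.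

## Logic of the disconnections

13 ⇒ 10 + 12 (from 11). The C6''=C7'' double bond is cut. The terminal isopropylidene has no geometry to control, so a carbonyl olefination removes it cheaply and leaves a γ,δ-unsaturated aldehyde, which is exactly the oxidation pattern needed for the next cut. The forward step must choose the aldehyde over the C4 ketone and must not open ring C; the free 5-OH, turned into its phenoxide in the flask, answers both demands.

10 ⇒ 9. The C4''–C5'' bond is cut, the alkene is moved from C2''=C3'' to C3''=C4'' and the C6'' carbonyl goes back to an O-vinyl group on C2''. A 4-methylalk-4-enal is the retron of the Claisen rearrangement, and this is the one cut that replaces the problem of alkene geometry by a carbinol centre whose configuration does not matter. A six-carbon, geometry-defined chain becomes a five-carbon branched one. The forward step must be purely thermal and neutral, at a temperature that ring C tolerates, and must pass through the chair with the arylmethyl group equatorial.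

9 ⇒ 7 + 8. The O–vinyl bond is cut, because vinyl ethers of secondary alcohols are made most simply by exchange with a bulk vinyl ether. C5'' and C6'' then come from a commodity chemical. The forward step must transfer the vinyl group to the C2'' hydroxyl only, near neutrality, and the product must be handled free of acid.

7 ⇒ 5 (through 6). The C2''–O bond is cut and the alkene is shifted back to C2''=C3''. Oxygenation with allylic transposition is what a photo-oxygenation does to a prenyl group, so no oxygen function has to be carried through the coupling. The side chain is reduced to plain prenyl. The forward step must take the hydrogen from the methyl group and not from C1'', and must use light that the flavanone does not absorb; control at C2'' is not needed.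

5 ⇒ 3 + 4. The C6–C1'' bond is cut. A neutral sp2–sp3 cross-coupling is preferred to acid-mediated Friedel–Crafts prenylation or base-mediated phenoxide alkylation, both of which threaten C2 and give C6/C8/O mixtures. The five-carbon unit comes from a catalogue tin reagent. The forward step must couple at the primary allyl terminus and tolerate the free 5-OH.

3 ⇒ 2. The C6–I bond is cut. The halogen marks C6, and the free 5-OH is the only handle that distinguishes C6 from C8. The forward step must mono-iodinate ortho to the chelated hydroxyl and leave C8 and ring B alone.

2 ⇒ 1. The two O–CH3 bonds at O7 and O3' are cut. This reaches a chiral-pool flavanone that already holds all three rings, the oxygenation pattern and the 2S centre, so no ring and no stereocentre has to be built. The forward step must methylate without strong base and spare the 5-OH.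

## Other disconnections considered

Alternative 1: The cut is C4–C4a of ring C. In the forward sense an alkyllithium exchanges the iodide at C4a of the open-chain ether A1 at about −100 °C, and the aryllithium closes ring C on the N-methoxy-N-methylamide carbonyl (Parham cyclisation) to give A2; removal of the acetal on O5 would then give 13.
- In its favour: the whole chain comes from a geraniol-derived unit and ring A is substituted before the ring is closed. On E geometry and on the C6/C8 question this plan is the equal or the better of the chosen one. The amide also stops the addition at the ketone stage.
- Against it here: C2 has to be created by asymmetric synthesis and carried through an acyclic β-aryloxy amide, whose α-protons invite quenching of the aryllithium and β-elimination of the phenoxide. The aryl–O–C2 bond must be made at an electron-rich benzylic carbon with a phenol flanked by iodine, where clean inversion is doubtful. The final acid step frees a phenol next to an acid-sensitive allylic chain.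
- Comparison: structurally it is more convergent; mechanistically it puts a strongly basic step on a base-labile centre, whereas the chosen route takes C2 from the chiral pool and meets a carbanion only once, with ring C shielded as the phenoxide. In step count the separate synthesis of A1 makes it clearly longer than seven steps.

Alternative 2: The cut is C4a–C5, so ring A is built last. Heating the dioxinone A3 would release an acylketene whose terminal carbon (C5) acylates C4a, the nucleophilic α-carbon of the dihydropyranone enol ether. The cyclic triketone would tautomerise to the aromatic 5,7-diol A4, and selective methylation of the non-chelated 7-OH would give 13.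
- In its favour: the chain sits on the carbon between the two future phenol carbons, so its position is fixed by construction and its geometry comes from a geranyl unit. On both points it is the equal or the better of the chosen plan. It needs no protecting groups, and aromatisation is a strong driving force.
- Against it here: C2 must again be made enantioselectively, and in A3 it sits in a 2-aryl-dihydropyranone that can open by the same retro-oxa-Michael path as a flavanone. The ketene is unmasked at a temperature no lower than that of the chosen Claisen step, so on thermal stress the two plans are equal.
- Comparison: the closure asks an acylketene to C-acylate a weakly nucleophilic vinylogous-ester carbon, and O-acylation, [4+2] addition across the enol ether and ketene dimerisation are plausible diversions; this is less predictable than a [3,3] shift. The long linear build of A3 makes the step economy worse.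

Alternative 3: The cut is C6–C1''. A magnesium-dependent aromatic prenyltransferase would transfer the geranyl group of geranyl diphosphate A6 to C6 of 1 and give A5; O-methylation at O7 and O3' as in step 1 would finish 13 in two steps.
- In its favour: on step economy it is clearly the better plan. It uses no tin or mercury and no protecting groups, the aqueous conditions are gentle on C2, and the E geometry is delivered intact from A6, which is also better than a selectivity that has to be earned in a rearrangement.
- Against it here: everything depends on an enzyme that accepts a flavanone methylated in ring B, uses a ten-carbon donor and chooses C6 over C8 and over oxygen. Flavanone prenyltransferases tend to favour C8 or the five-carbon donor, so such a catalyst would have to be found or engineered. Scale is limited by enzyme supply, substrate solubility and the cost of A6.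
- Comparison: both plans make the same aryl–allyl connection at C6, there by enzyme-guided Friedel–Crafts alkylation, here by hydroxyl-directed iodination and cross-coupling. The chosen plan spends five more steps to obtain position and geometry from substrate control with catalogue reagents; where a suitable enzyme is in hand, this alternative would be preferred.

Key step: step 6

Assumption: 1 is used at an enantiomeric purity confirmed on receipt, and 6, 7 and 9 are carried as mixtures of C2'' epimers because that centre is erased in step 6. The structures of 9, 10 and the starting materials were checked atom by atom against 13 (C6 attachment, 2S, E) and needed no correction; the 5-OH of 9 is kept free on purpose (see steps 2, 6 and 7).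

## Route

Step 1
Reactants: 1 (2S)-hesperetin [(2S)-5,7,3'-trihydroxy-4'-methoxyflavanone]
Product: 2 (2S)-5-hydroxy-7,3',4'-trimethoxyflavanone
Conditions: TMSCHN2 (2 M in hexanes, 3 equiv), i-Pr2NEt (1 equiv), MeOH–MeCN 1:9, 0 → 25 °C
Reagents that add atoms: trimethylsilyldiazomethane, C[Si](C)(C)C=[N+]=[N-] (one carbon for each new O-methyl group)
Why: Diazoalkane O-methylation of phenols: the 7-OH and 3'-OH protonate the reagent, methanol removes the silyl group and the phenoxide is methylated by the resulting diazonium ion, while the 5-OH is held in its hydrogen bond to the C4 carbonyl and is expected to stay free. No strong base or heat is used, so ring C should stay closed and C2 untouched.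

Step 2
Reactants: 2 (2S)-5-hydroxy-7,3',4'-trimethoxyflavanone
Product: 3 (2S)-5-hydroxy-6-iodo-7,3',4'-trimethoxyflavanone
Conditions: NIS (1.05 equiv), DMF, 0 → 25 °C, dark
Reagents that add atoms: N-iodosuccinimide, O=C1CCC(=O)N1I
Why: Electrophilic aromatic iodination: ring A with its free phenol is the most nucleophilic part of the molecule, and the 5-OH should steer the electrophile to its own ortho carbon C6 rather than to C8, which has no hydroxyl next to it. The conditions are neutral, and the position of the iodine should be confirmed by the long-range C–H correlations of the chelated hydroxyl before going on.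

Step 3
Reactants: 3 (2S)-5-hydroxy-6-iodo-7,3',4'-trimethoxyflavanone; 4 tributyl(3-methylbut-2-enyl)stannane
Product: 5 (2S)-5-hydroxy-7,3',4'-trimethoxy-6-(3-methylbut-2-enyl)flavanone
Conditions: 4 (1.5 equiv), Pd(PPh3)4 (5 mol%), DMF (degassed), 90 °C; filtration through KF on silica
Reagents that add atoms: tributyl(3-methylbut-2-enyl)stannane (compound 4), CCCC[Sn](CCCC)(CCCC)CC=C(C)C
Why: Stille cross-coupling: zerovalent palladium inserts into the C6–I bond, the allyl group is transferred from tin, and reductive elimination at the less hindered allyl terminus should give the linear prenyl arene. The reaction needs no base and tolerates the free phenol and the ketone.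

Step 4
Reactants: 5 (2S)-5-hydroxy-7,3',4'-trimethoxy-6-(3-methylbut-2-enyl)flavanone
Product: 7 (2S)-5-hydroxy-6-(2-hydroxy-3-methylbut-3-enyl)-7,3',4'-trimethoxyflavanone (both C2'' epimers), via secondary allylic hydroperoxide 6 (not isolated)
Conditions: O2, tetraphenylporphyrin (1 mol%), CH2Cl2, visible light (λ > 500 nm), 0 °C; then PPh3 (1.2 equiv), 0 → 25 °C
Reagents that add atoms: dioxygen, O=O
Why: Schenck ene reaction of singlet oxygen followed by phosphine reduction of the hydroperoxide: oxygen adds to C2'', a hydrogen leaves the Z-methyl group on the crowded side of the alkene and the double bond moves to C3''=C4''. Abstraction from C1'' should be disfavoured because the di-ortho-substituted arylmethyl group cannot easily turn a C–H bond perpendicular to the alkene plane; the regioisomeric alcohol that is still expected as a by-product is removed by chromatography. The C2'' centre is formed without control and both epimers are used, and the long-wavelength light avoids exciting the flavanone.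

Step 5
Reactants: 7 (2S)-5-hydroxy-6-(2-hydroxy-3-methylbut-3-enyl)-7,3',4'-trimethoxyflavanone; 8 ethyl vinyl ether
Product: 9 (2S)-5-hydroxy-7,3',4'-trimethoxy-6-[3-methyl-2-(vinyloxy)but-3-enyl]flavanone (both C2'' epimers)
Conditions: 8 (solvent), Hg(OAc)2 (0.3 equiv), reflux (33 °C); NaHCO3 work-up, neutral alumina
Reagents that add atoms: ethyl vinyl ether (compound 8), C=COCC
Why: Transvinylation catalysed by divalent mercury: reversible alkoxymercuration of the vinyl ether and loss of ethanol pass the vinyl group to the secondary alcohol, and the large excess of 8 drives the equilibrium; unreacted 7 is recycled. The chelated 5-OH is a poor nucleophile and should not take part, and the conditions are close to neutral and near room temperature.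

Step 6
Reactants: 9 (2S)-5-hydroxy-7,3',4'-trimethoxy-6-[3-methyl-2-(vinyloxy)but-3-enyl]flavanone
Product: 10 (2S)-5-hydroxy-7,3',4'-trimethoxy-6-[(2E)-3-methyl-6-oxohex-2-enyl]flavanone
Conditions: toluene (degassed, 0.02 M), 2,6-di-tert-butyl-4-methylpyridine (5 mol%), silanised sealed tube, 105–110 °C, argon, dark
Reagents that add atoms: none
Why: This is an aliphatic Claisen rearrangement, a concerted suprafacial [3,3] sigmatropic shift in which the vinyl CH2 of 9 bonds to C4'' while the C2''–O bond breaks, giving the C2''=C3'' alkene and the aldehyde at C6''. The closest known reaction type is the thermal rearrangement of vinyl ethers of secondary 2-methylallylic alcohols to (E)-4-methylalk-4-enals. No ring is closed and no stereocentre is made; the C2'' carbinol centre is consumed, so both epimers of 9 converge on one product. The step needs E over Z selectivity: in the chair transition state the C1'' arylmethyl group on C2'' takes the pseudoequatorial position, which places it anti to C4'' in the new alkene, while the pseudoaxial arrangement that leads to the Z isomer is penalised by a 1,3-diaxial contact with the vinyl-ether C–H. That penalty is modest for an unsubstituted vinyl ether, so a small share of the Z isomer must be reckoned with and would be removed at this stage on AgNO3-impregnated silica. The alkyl substituent on the carbinol carbon accelerates the shift enough for it to run near 110 °C, and the neutral aprotic medium, the hindered acid scavenger and silanised glass keep acid from the vinyl ether and base from C3, so ring C should stay closed and C2 should keep its configuration. The chelated 5-OH is left free on purpose: locked to the C4 carbonyl, it should be too weak an acid to add to the vinyl ether, and it is needed in step 7.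

Step 7
Reactants: 10 (2S)-5-hydroxy-7,3',4'-trimethoxy-6-[(2E)-3-methyl-6-oxohex-2-enyl]flavanone; 11 isopropyltriphenylphosphonium iodide
Product: 13 (2S)-5-hydroxy-7,3',4'-trimethoxy-6-[(2E)-3,7-dimethylocta-2,6-dienyl]flavanone (CNP0310479.1), via isopropylidenetriphenylphosphorane 12 (not isolated)
Conditions: 11 (2.5 equiv), KN(SiMe3)2 (2.4 equiv), THF, 0 °C; then 10, −78 → −20 °C; aq. NH4Cl at −20 °C
Reagents that add atoms: isopropyltriphenylphosphonium iodide (compound 11), CC(C)[P+](c1ccccc1)(c1ccccc1)c1ccccc1.[I-]
Why: Wittig olefination with a non-stabilised ylide: the first equivalent of 12 turns the 5-OH into its phenoxide, which makes the C4 carbonyl a vinylogous carboxylate and disfavours deprotonation at C3, so the remaining ylide should add only to the aldehyde. The new alkene carries two identical methyl groups and creates no stereo-element; C2 and the C2''=C3'' geometry are not involved.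

## Compound list

1 | (2S)-hesperetin, (2S)-5,7,3'-trihydroxy-4'-methoxyflavanone | COc1ccc([C@@H]2CC(=O)c3c(O)cc(O)cc3O2)cc1O | starting material
2 | (2S)-5-hydroxy-7,3',4'-trimethoxyflavanone | COc1ccc([C@@H]2CC(=O)c3c(cc(OC)cc3O)O2)cc1OC | intermediate
3 | (2S)-5-hydroxy-6-iodo-7,3',4'-trimethoxyflavanone | COc1ccc([C@@H]2CC(=O)c3c(cc(OC)c(I)c3O)O2)cc1OC | intermediate
4 | tributyl(3-methylbut-2-enyl)stannane | CCCC[Sn](CCCC)(CCCC)CC=C(C)C | starting material
5 | (2S)-5-hydroxy-7,3',4'-trimethoxy-6-(3-methylbut-2-enyl)flavanone | COc1ccc([C@@H]2CC(=O)c3c(cc(OC)c(CC=C(C)C)c3O)O2)cc1OC | intermediate
6 | (2S)-6-(2-hydroperoxy-3-methylbut-3-enyl)-5-hydroxy-7,3',4'-trimethoxyflavanone, both C2'' epimers (not isolated) | COc1ccc([C@@H]2CC(=O)c3c(cc(OC)c(CC(OO)C(C)=C)c3O)O2)cc1OC | intermediate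
7 | (2S)-5-hydroxy-6-(2-hydroxy-3-methylbut-3-enyl)-7,3',4'-trimethoxyflavanone, both C2'' epimers | COc1ccc([C@@H]2CC(=O)c3c(cc(OC)c(CC(O)C(C)=C)c3O)O2)cc1OC | intermediate
8 | ethyl vinyl ether | C=COCC | starting material
9 | (2S)-5-hydroxy-7,3',4'-trimethoxy-6-[3-methyl-2-(vinyloxy)but-3-enyl]flavanone, both C2'' epimers | COc1ccc([C@@H]2CC(=O)c3c(cc(OC)c(CC(OC=C)C(C)=C)c3O)O2)cc1OC | intermediate
10 | (2S)-5-hydroxy-7,3',4'-trimethoxy-6-[(2E)-3-methyl-6-oxohex-2-enyl]flavanone | COc1ccc([C@@H]2CC(=O)c3c(cc(OC)c(C/C=C(\C)CCC=O)c3O)O2)cc1OC | intermediate
11 | isopropyltriphenylphosphonium iodide | CC(C)[P+](c1ccccc1)(c1ccccc1)c1ccccc1.[I-] | starting material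
12 | isopropylidenetriphenylphosphorane (not isolated) | CC(C)=P(c1ccccc1)(c1ccccc1)c1ccccc1 | intermediate
13 | (2S)-5-hydroxy-7,3',4'-trimethoxy-6-[(2E)-3,7-dimethylocta-2,6-dienyl]flavanone, CNP0310479.1 | COc1ccc([C@@H]2CC(=O)c3c(cc(OC)c(C/C=C(\C)CCC=C(C)C)c3O)O2)cc1OC | target

## Step count and least certain steps

Total: 7 steps. Longest linear sequence: 7 steps (1 → 13); 4, 8 and 11 are purchased.

Step 6 (key step). What may go wrong is partial loss of geometric control through the chair with the arylmethyl group axial, slow thermal opening and reclosure of ring C that erodes the configuration at C2, or acid-promoted loss of the vinyl group before the shift. The first is intrinsic, because an unsubstituted vinyl ether offers only a C–H as 1,3-diaxial partner. Fallback: from 3, the whole chain would be attached in one Stille coupling (Pd(PPh3)4, DMF, 80 °C) with tributyl[(2E)-3,7-dimethylocta-2,6-dienyl]stannane F1, itself made from geranyl chloride and Bu3SnLi; this comes back to the route at 13 and relies on the allyl–palladium intermediate not scrambling geometry.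

Step 4. What may go wrong is competing hydrogen abstraction at the benzylic C1'' instead of the methyl group, and photo-oxidation of the phenolic ring, because singlet oxygen discriminates only weakly between the two allylic positions on the crowded side of a trisubstituted alkene. Fallback: from 5, oxidative cleavage of the prenyl alkene (OsO4 cat., NaIO4, THF–H2O) would give the arylacetaldehyde (2S)-5-hydroxy-7,3',4'-trimethoxy-6-(2-oxoethyl)flavanone F2, and a Nozaki–Hiyama–Kishi addition of 2-bromopropene (CrCl2, NiCl2 cat., DMF), which is selective for aldehydes over ketones, would place the oxygen unambiguously at C2'' and come back to the route at 7.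

Step 5. What may go wrong is stalling of the exchange equilibrium and consumption of the mercury catalyst by mercuration at C8 or by phenol-assisted oxymercuration of the 1,1-disubstituted alkene. Fallback: from 7, acid-catalysed addition to 8 (PPTS, CH2Cl2, 0 °C) would give the mixed acetal (2S)-6-[2-(1-ethoxyethoxy)-3-methylbut-3-enyl]-5-hydroxy-7,3',4'-trimethoxyflavanone F3, and elimination of the ethoxy group with TMSOTf and Et3N (CH2Cl2, −20 °C) would come back to the route at 9. The phenol uses up a further equivalent of the reagent pair and is freed again on mild methanolic work-up.

Step 7. What may go wrong is enolisation at C3 or addition at C4 by the excess basic ylide, which would open ring C and racemise C2, and incomplete olefination by this hindered ylide. Fallback: from 10, aldehyde-selective Takai methylenation (CH2I2, Zn, Ti(Oi-Pr)4, THF), which is not basic, would give the terminal alkene (2S)-5-hydroxy-7,3',4'-trimethoxy-6-[(2E)-3-methylhepta-2,6-dienyl]flavanone F4, and cross-metathesis with 2-methyl-2-butene (second-generation Grubbs catalyst, 40 °C), to which the internal trisubstituted alkene should be inert, would come back to the route at 13.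

Step 2. What may go wrong is iodination at C8 or twofold iodination, because both free positions of ring A are activated and the directing effect of a chelated hydroxyl is only moderate. Fallback: from 2, palladium-catalysed O-allylation of the 5-OH with allyl methyl carbonate (Pd(PPh3)4, THF) would give (2S)-5-(allyloxy)-7,3',4'-trimethoxyflavanone F5. Aromatic Claisen rearrangement (o-dichlorobenzene, about 180 °C), for which C6 is the only open ortho position, would give (2S)-6-allyl-5-hydroxy-7,3',4'-trimethoxyflavanone F6. Cross-metathesis with 2-methyl-2-butene (second-generation Grubbs catalyst) would then turn the allyl into the prenyl group and come back to the route at 5, by-passing steps 2 and 3 at the price of one hot step whose effect on C2 would have to be checked.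

## Further compounds

F1 | step 6 | tributyl[(2E)-3,7-dimethylocta-2,6-dienyl]stannane | CCCC[Sn](CCCC)(CCCC)C/C=C(\C)CCC=C(C)C
F2 | step 4 | (2S)-5-hydroxy-7,3',4'-trimethoxy-6-(2-oxoethyl)flavanone | COc1ccc([C@@H]2CC(=O)c3c(cc(OC)c(CC=O)c3O)O2)cc1OC
F3 | step 5 | (2S)-6-[2-(1-ethoxyethoxy)-3-methylbut-3-enyl]-5-hydroxy-7,3',4'-trimethoxyflavanone | COc1ccc([C@@H]2CC(=O)c3c(cc(OC)c(CC(OC(C)OCC)C(C)=C)c3O)O2)cc1OC
F4 | step 7 | (2S)-5-hydroxy-7,3',4'-trimethoxy-6-[(2E)-3-methylhepta-2,6-dienyl]flavanone | COc1ccc([C@@H]2CC(=O)c3c(cc(OC)c(C/C=C(\C)CCC=C)c3O)O2)cc1OC
F5 | step 2 | (2S)-5-(allyloxy)-7,3',4'-trimethoxyflavanone | COc1ccc([C@@H]2CC(=O)c3c(cc(OC)cc3OCC=C)O2)cc1OC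
F6 | step 2 | (2S)-6-allyl-5-hydroxy-7,3',4'-trimethoxyflavanone | COc1ccc([C@@H]2CC(=O)c3c(cc(OC)c(CC=C)c3O)O2)cc1OC
A1 | alternative 1 | (3S)-3-(3,4-dimethoxyphenyl)-3-[4-geranyl-2-iodo-5-methoxy-3-(methoxymethoxy)phenoxy]-N-methoxy-N-methylpropanamide | CON(C)C(=O)C[C@@H](c1ccc(OC)c(OC)c1)Oc1cc(OC)c(C/C=C(\C)CCC=C(C)C)c(OCOC)c1I
A2 | alternative 1 | (2S)-6-geranyl-5-(methoxymethoxy)-7,3',4'-trimethoxyflavanone | COCOc1c(C/C=C(\C)CCC=C(C)C)c(OC)cc2c1C(=O)C[C@@H](c1ccc(OC)c(OC)c1)O2
A3 | alternative 2 | (2S)-2-(3,4-dimethoxyphenyl)-6-[(5-geranyl-2,2-dimethyl-4-oxo-4H-1,3-dioxin-6-yl)methyl]-2,3-dihydro-4H-pyran-4-one | O=C1C[C@@H](c2ccc(OC)c(OC)c2)OC(CC2=C(C/C=C(\C)CCC=C(C)C)C(=O)OC(C)(C)O2)=C1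
A4 | alternative 2 | (2S)-6-geranyl-5,7-dihydroxy-3',4'-dimethoxyflavanone | O=C1C[C@@H](c2ccc(OC)c(OC)c2)Oc2cc(O)c(C/C=C(\C)CCC=C(C)C)c(O)c21
A5 | alternative 3 | (2S)-6-geranylhesperetin | COc1ccc([C@@H]2CC(=O)c3c(cc(O)c(C/C=C(\C)CCC=C(C)C)c3O)O2)cc1O
A6 | alternative 3 | geranyl diphosphate | CC(C)=CCC/C(C)=C/COP(=O)(O)OP(=O)(O)O
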